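**Retrosynthetic overview**
- The target is reached by ketal removal from a butenolide acid; the ring C3=C4 double bond comes from α-selenenylation and selenoxide syn-elimination of the saturated all-trans 4-methyl paraconic acid.
- The 4-methyl group is installed by dianion alkylation of the paraconic acid, which is released from its chiral imide by LiOOH.
- Key disconnection, ring C2–C3: Evans syn-aldol of the (R)-4-benzyloxazolidinone imide of monomethyl succinate with 14-(2-methyl-1,3-dioxolan-2-yl)tetradecanal; this sets the (S) carbinol centre.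
- The aldehyde comes from ω-pentadecalactone: Weinreb amide, MeMgBr, ketalisation, Swern oxidation.
- Ring order: dioxolane (protecting ring, step 3), then the γ-lactone (closed right after the aldol, step 6), which is dehydrogenated to the butenolide (step 10); the dioxolane is opened last (step 11).

Assumption: the stereocentre is read as (S) (O > ring C3 > chain CH2 > H); ring positions below use oxolane numbering (O1, C2 alkyl, C3 carboxyl, C4 methyl, C5 carbonyl).

**Step 1**
Reactants: 1 ω-pentadecalactone (oxacyclohexadecan-2-one)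
Product: 2 15-hydroxy-N-methoxy-N-methylpentadecanamide
Conditions: MeNH(OMe)·HCl, AlMe3, CH2Cl2, 0 °C → rt; 1 M HCl
Reagents that add atoms: N,O-dimethylhydroxylamine hydrochloride, CNOC.Cl
Why: Weinreb aminolysis of a lactone with the aluminium amide made from AlMe3 and the amine hydrochloride opens the macrolactone irreversibly, since a 16-membered ring does not re-close.

**Step 2**
Reactants: 2 15-hydroxy-N-methoxy-N-methylpentadecanamide
Product: 3 16-hydroxyhexadecan-2-one
Conditions: MeMgBr (3 equiv), THF, 0 °C; 1 M HCl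
Reagents that add atoms: methylmagnesium bromide, C[Mg]Br
Why: Grignard addition to a Weinreb amide stops at the ketone because the chelated tetrahedral intermediate survives until quench (the first equivalent only deprotonates the OH).

**Step 3**
Reactants: 3 16-hydroxyhexadecan-2-one
Product: 4 14-(2-methyl-1,3-dioxolan-2-yl)tetradecan-1-ol
Conditions: ethylene glycol, p-TsOH (cat.), PhMe, reflux, Dean–Stark
Reagents that add atoms: ethylene glycol, OCCO
Why: Acid-catalysed ketalisation with azeotropic water removal masks the enolisable methyl ketone for the later enolate steps.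

**Step 4**
Reactants: 4 14-(2-methyl-1,3-dioxolan-2-yl)tetradecan-1-ol
Product: 5 14-(2-methyl-1,3-dioxolan-2-yl)tetradecanal
Conditions: (COCl)2, DMSO, CH2Cl2, −78 °C; Et3N, −78 → 0 °C
Reagents that add atoms: none
Why: Swern oxidation stops cleanly at the aldehyde under non-acidic conditions that leave the ketal intact.

**Step 5**
Reactants: 6 (R)-4-benzyloxazolidin-2-one; 7 methyl 4-chloro-4-oxobutanoate
Product: 9 methyl 4-[(R)-4-benzyl-2-oxooxazolidin-3-yl]-4-oxobutanoate, via N-lithio oxazolidinone 8 (not isolated)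
Conditions: n-BuLi, THF, −78 °C; 7, −78 → 0 °C
Reagents that add atoms: none
Why: N-acylation of the lithiated oxazolidinone occurs only at the acid chloride, which is far more electrophilic than the methyl ester at −78 °C.

**Step 6**
Reactants: 9 methyl 4-[(R)-4-benzyl-2-oxooxazolidin-3-yl]-4-oxobutanoate; 5 14-(2-methyl-1,3-dioxolan-2-yl)tetradecanal
Product: 12 (R)-4-benzyl-3-{(2S,3R)-2-[13-(2-methyl-1,3-dioxolan-2-yl)tridecyl]-5-oxotetrahydrofuran-3-carbonyl}oxazolidin-2-one, via Z-boron enolate 10 (not isolated), via syn-aldol hydroxy ester 11 (not isolated)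
Conditions: Bu2BOTf, iPr2NEt, CH2Cl2, 0 °C; 5, −78 → 0 °C; 30% H2O2, MeOH, pH 7 NaH2PO4/Na2HPO4 buffer; PPTS (cat.), PhMe, 50 °C
Reagents that add atoms: none
Why: Evans syn-aldol through the Z(O) boron enolate and a Zimmerman–Traxler chair, with the aldehyde adding to the enolate face away from the benzyl group, gives the (S) carbinol from the (R)-auxiliary, and the γ-hydroxy ester then lactonises to the trans lactone.

**Step 7**
Reactants: 12 (R)-4-benzyl-3-{(2S,3R)-2-[13-(2-methyl-1,3-dioxolan-2-yl)tridecyl]-5-oxotetrahydrofuran-3-carbonyl}oxazolidin-2-one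
Product: 13 (2S,3R)-2-[13-(2-methyl-1,3-dioxolan-2-yl)tridecyl]-5-oxotetrahydrofuran-3-carboxylic acid
Conditions: LiOH, 30% H2O2, THF/H2O, 0 °C; Na2SO3; cold 1 M HCl to pH 3
Reagents that add atoms: hydrogen peroxide (acting as LiOOH), OO
Why: Lithium hydroperoxide cleaves the exocyclic imide carbonyl selectively (auxiliary 6 is recovered), and any opened lactone re-closes on acidification without touching C2.

**Step 8**
Reactants: 13 (2S,3R)-2-[13-(2-methyl-1,3-dioxolan-2-yl)tridecyl]-5-oxotetrahydrofuran-3-carboxylic acid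
Product: 15 (2S,3R,4R)-4-methyl-2-[13-(2-methyl-1,3-dioxolan-2-yl)tridecyl]-5-oxotetrahydrofuran-3-carboxylic acid, via disodium enolate carboxylate 14 (not isolated)
Conditions: NaN(SiMe3)2 (2.3 equiv), THF, −78 °C; MeI, −78 → −40 °C; cold 1 M HCl to pH 3
Reagents that add atoms: iodomethane, CI
Why: Dianion alkylation, in which the carboxylate shields C3–H from deprotonation and the lactone enolate takes MeI anti to the carboxylate, gives the all-trans acid (this centre becomes sp2 later, so its ratio is not critical).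

**Step 9**
Reactants: 15 (2S,3R,4R)-4-methyl-2-[13-(2-methyl-1,3-dioxolan-2-yl)tridecyl]-5-oxotetrahydrofuran-3-carboxylic acid
Product: 17 (2S,3R,4R)-4-methyl-2-[13-(2-methyl-1,3-dioxolan-2-yl)tridecyl]-5-oxo-4-(phenylselanyl)tetrahydrofuran-3-carboxylic acid, via dilithium enolate carboxylate 16 (not isolated)
Conditions: LiN(iPr)2 (2.5 equiv), THF, −78 → −30 °C; PhSeCl, −78 °C; cold 1 M HCl to pH 3
Reagents that add atoms: phenylselenenyl chloride, Cl[Se]c1ccccc1
Why: α-Selenenylation of the lactone enolate occurs anti to the C3 carboxylate, which places selenium cis to C3–H as the next step requires.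

**Step 10**
Reactants: 17 (2S,3R,4R)-4-methyl-2-[13-(2-methyl-1,3-dioxolan-2-yl)tridecyl]-5-oxo-4-(phenylselanyl)tetrahydrofuran-3-carboxylic acid
Product: 19 (S)-4-methyl-2-[13-(2-methyl-1,3-dioxolan-2-yl)tridecyl]-5-oxo-2,5-dihydrofuran-3-carboxylic acid, via selenoxide 18 (not isolated)
Conditions: 30% H2O2, pyridine, CH2Cl2, 0 °C → rt
Reagents that add atoms: none
Why: Selenoxide syn-elimination toward the cis C3–H gives the doubly conjugated tetrasubstituted butenolide under near-neutral conditions that leave the C2 stereocentre and the ketal untouched.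

**Step 11**
Reactants: 19 (S)-4-methyl-2-[13-(2-methyl-1,3-dioxolan-2-yl)tridecyl]-5-oxo-2,5-dihydrofuran-3-carboxylic acid
Product: 20 (S)-4-methyl-5-oxo-2-(14-oxopentadecyl)-2,5-dihydrofuran-3-carboxylic acid
Conditions: 1 M HCl, THF, rt
Reagents that add atoms: water, O
Why: Acid-catalysed ketal hydrolysis frees the methyl ketone, and with no base present the butenolide γ-stereocentre cannot epimerise.

**Compound list**
1 | ω-pentadecalactone (oxacyclohexadecan-2-one) | O=C1CCCCCCCCCCCCCCO1 | starting material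
2 | 15-hydroxy-N-methoxy-N-methylpentadecanamide | CON(C)C(=O)CCCCCCCCCCCCCCO | intermediate
3 | 16-hydroxyhexadecan-2-one | CC(=O)CCCCCCCCCCCCCCO | intermediate
4 | 14-(2-methyl-1,3-dioxolan-2-yl)tetradecan-1-ol | CC1(CCCCCCCCCCCCCCO)OCCO1 | intermediate
5 | 14-(2-methyl-1,3-dioxolan-2-yl)tetradecanal | CC1(CCCCCCCCCCCCCC=O)OCCO1 | intermediate
6 | (R)-4-benzyloxazolidin-2-one | O=C1N[C@H](Cc2ccccc2)CO1 | starting material
7 | methyl 4-chloro-4-oxobutanoate | COC(=O)CCC(Cl)=O | starting material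
8 | lithium (R)-4-benzyl-2-oxooxazolidin-3-ide (N-lithio oxazolidinone) | [Li+].O=C1[N-][C@H](Cc2ccccc2)CO1 | intermediate (not isolated)
9 | methyl 4-[(R)-4-benzyl-2-oxooxazolidin-3-yl]-4-oxobutanoate | COC(=O)CCC(=O)N1[C@H](Cc2ccccc2)COC1=O | intermediate
10 | dibutylboron (Z)-enolate of 9 | COC(=O)C/C=C(\OB(CCCC)CCCC)N1[C@H](Cc2ccccc2)COC1=O | intermediate (not isolated)
11 | methyl (3R,4S)-3-[(R)-4-benzyl-2-oxooxazolidine-3-carbonyl]-4-hydroxy-17-(2-methyl-1,3-dioxolan-2-yl)heptadecanoate | COC(=O)C[C@@H](C(=O)N1[C@H](Cc2ccccc2)COC1=O)[C@@H](O)CCCCCCCCCCCCCC2(C)OCCO2 | intermediate (not isolated)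
12 | (R)-4-benzyl-3-{(2S,3R)-2-[13-(2-methyl-1,3-dioxolan-2-yl)tridecyl]-5-oxotetrahydrofuran-3-carbonyl}oxazolidin-2-one | O=C1C[C@@H](C(=O)N2[C@H](Cc3ccccc3)COC2=O)[C@H](CCCCCCCCCCCCCC3(C)OCCO3)O1 | intermediate
13 | (2S,3R)-2-[13-(2-methyl-1,3-dioxolan-2-yl)tridecyl]-5-oxotetrahydrofuran-3-carboxylic acid | O=C1C[C@@H](C(=O)O)[C@H](CCCCCCCCCCCCCC2(C)OCCO2)O1 | intermediate
14 | disodium enolate carboxylate of 13 | [Na+].[Na+].[O-]C1=C[C@@H](C(=O)[O-])[C@H](CCCCCCCCCCCCCC2(C)OCCO2)O1 | intermediate (not isolated)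
15 | (2S,3R,4R)-4-methyl-2-[13-(2-methyl-1,3-dioxolan-2-yl)tridecyl]-5-oxotetrahydrofuran-3-carboxylic acid | O=C1[C@H](C)[C@@H](C(=O)O)[C@H](CCCCCCCCCCCCCC2(C)OCCO2)O1 | intermediate
16 | dilithium enolate carboxylate of 15 | [Li+].[Li+].[O-]C1=C(C)[C@@H](C(=O)[O-])[C@H](CCCCCCCCCCCCCC2(C)OCCO2)O1 | intermediate (not isolated)
17 | (2S,3R,4R)-4-methyl-2-[13-(2-methyl-1,3-dioxolan-2-yl)tridecyl]-5-oxo-4-(phenylselanyl)tetrahydrofuran-3-carboxylic acid | O=C1[C@](C)([Se]c2ccccc2)[C@@H](C(=O)O)[C@H](CCCCCCCCCCCCCC2(C)OCCO2)O1 | intermediate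
18 | selenoxide of 17 (mixture at selenium) | O=C1[C@](C)([Se](=O)c2ccccc2)[C@@H](C(=O)O)[C@H](CCCCCCCCCCCCCC2(C)OCCO2)O1 | intermediate (not isolated)
19 | (S)-4-methyl-2-[13-(2-methyl-1,3-dioxolan-2-yl)tridecyl]-5-oxo-2,5-dihydrofuran-3-carboxylic acid | CC1(CCCCCCCCCCCCC[C@@H]2OC(=O)C(C)=C2C(=O)O)OCCO1 | intermediate
20 | (S)-4-methyl-5-oxo-2-(14-oxopentadecyl)-2,5-dihydrofuran-3-carboxylic acid | CC(=O)CCCCCCCCCCCCC[C@@H]1OC(=O)C(C)=C1C(=O)O | target

**Totals**
Total steps: 11. Longest linear sequence: 10 steps (steps 1–4, then 6–11); the auxiliary branch is step 5.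

**Three steps most likely to fail**

Step 6 (aldol and lactonisation). The risks are unclean enolisation of an imide that also carries an ester, and incomplete or messy ring closure. The fallback sets out from 6 and 5 and carries the future lactone carbonyl as a vinyl group. Compound 6 is acylated (n-BuLi, pent-4-enoyl chloride) to (R)-4-benzyl-3-(pent-4-enoyl)oxazolidin-2-one F1. The Bu2BOTf/iPr2NEt aldol of F1 with 5 gives (R)-4-benzyl-3-[(2R,3S)-2-allyl-3-hydroxy-16-(2-methyl-1,3-dioxolan-2-yl)hexadecanoyl]oxazolidin-2-one F2. Ozonolysis (O3, CH2Cl2, −78 °C; Me2S) unmasks an aldehyde that closes onto the hydroxyl to give (R)-4-benzyl-3-{(2S,3R)-5-hydroxy-2-[13-(2-methyl-1,3-dioxolan-2-yl)tridecyl]tetrahydrofuran-3-carbonyl}oxazolidin-2-one F3. Oxidation of the lactol (TEMPO, PhI(OAc)2) comes back to the route at 12.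

Step 9 (selenenylation of the hindered tertiary dianion). The risks are incomplete enolisation or the wrong face selectivity. The fallback sets out from 13 and avoids both the methylation and the selenium chemistry. Carboxylation with MeOMgOCO2Me (DMF, 135 °C), followed by cold aqueous HCl that also removes the ketal, gives (2S,3R)-5-oxo-2-(14-oxopentadecyl)tetrahydrofuran-3,4-dicarboxylic acid F4. Decarboxylative Mannich methylenation (aq. HCHO, N-methylaniline, NaOAc, AcOH, rt) gives (2S,3R)-4-methylene-5-oxo-2-(14-oxopentadecyl)tetrahydrofuran-3-carboxylic acid F5. Exo-to-endo isomerisation by brief warming with Ac2O/Et3N and aqueous hydrolysis (the mixed anhydride acidifies C3–H) comes back to the route at 20.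

Step 10 (regiochemistry of the selenoxide elimination, endo versus exo). The fallback sets out from 15 and replaces the syn-elimination by an E1cB dehydration that can only run toward C3–H. Dianion 16 is hydroxylated with 2-(phenylsulfonyl)-3-phenyloxaziridine to (2S,3S,4R)-4-hydroxy-4-methyl-2-[13-(2-methyl-1,3-dioxolan-2-yl)tridecyl]-5-oxotetrahydrofuran-3-carboxylic acid F6. Treatment with Ac2O, Et3N and DMAP (cat.) in CH2Cl2 at 0 °C (O-acetylation and mixed anhydride formation, loss of acetate from the C3 enolate, then aqueous hydrolysis) comes back to the route at 19.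

**Further compounds**
F1 | step 6 | (R)-4-benzyl-3-(pent-4-enoyl)oxazolidin-2-one | C=CCCC(=O)N1[C@H](Cc2ccccc2)COC1=O
F2 | step 6 | (R)-4-benzyl-3-[(2R,3S)-2-allyl-3-hydroxy-16-(2-methyl-1,3-dioxolan-2-yl)hexadecanoyl]oxazolidin-2-one | C=CC[C@@H](C(=O)N1[C@H](Cc2ccccc2)COC1=O)[C@@H](O)CCCCCCCCCCCCCC2(C)OCCO2
F3 | step 6 | (R)-4-benzyl-3-{(2S,3R)-5-hydroxy-2-[13-(2-methyl-1,3-dioxolan-2-yl)tridecyl]tetrahydrofuran-3-carbonyl}oxazolidin-2-one (anomer mixture) | OC1C[C@@H](C(=O)N2[C@H](Cc3ccccc3)COC2=O)[C@H](CCCCCCCCCCCCCC3(C)OCCO3)O1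
F4 | step 9 | (2S,3R)-5-oxo-2-(14-oxopentadecyl)tetrahydrofuran-3,4-dicarboxylic acid (C4 epimers) | O=C1C(C(=O)O)[C@@H](C(=O)O)[C@H](CCCCCCCCCCCCCC(C)=O)O1
F5 | step 9 | (2S,3R)-4-methylene-5-oxo-2-(14-oxopentadecyl)tetrahydrofuran-3-carboxylic acid | O=C1C(=C)[C@@H](C(=O)O)[C@H](CCCCCCCCCCCCCC(C)=O)O1
F6 | step 10 | (2S,3S,4R)-4-hydroxy-4-methyl-2-[13-(2-methyl-1,3-dioxolan-2-yl)tridecyl]-5-oxotetrahydrofuran-3-carboxylic acid | O=C1[C@](C)(O)[C@@H](C(=O)O)[C@H](CCCCCCCCCCCCCC2(C)OCCO2)O1
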